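**Retrosynthetic overview**
- Ring C (the pyranone) is formed last: cutting C4–C3 and O1–C2 of the chromone gives salicylaldehyde 5 (ring A) and aryl methyl ynol ether 10 (ring B plus the 3-OMe carbon), joined by a new rhodium-catalysed oxidative C–H/O–H annulation.
- 5 comes from ortho-formylation of 2,3,4-trimethoxyphenol 3, which comes from Dakin-type oxidation of 2,3,4-trimethoxybenzaldehyde 1.
- 10 comes from enol triflate formation and elimination of α-methoxy ketone 8, made by Friedel–Crafts acylation of anisole 6 with methoxyacetyl chloride 7.
- Rings A and B are bought preformed; all five methoxy groups are in place before the ring-forming step.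

Assumption: auranetin (3,6,7,8,4'-pentamethoxyflavone) has no stereocentre and no stereogenic double bond, so "single enantiomer" is taken to mean the one achiral structure drawn.

**Step 1**
Reactants: 1 2,3,4-trimethoxybenzaldehyde
Product: 3 2,3,4-trimethoxyphenol, via aryl formate 2 (not isolated)
Conditions: mCPBA (1.2 equiv), CH2Cl2, 0 °C to rt; then HCl (cat.), MeOH, rt
Reagents that add atoms: mCPBA (3-chloroperoxybenzoic acid), OOC(=O)c1cccc(Cl)c1
Why: Dakin-type Baeyer–Villiger oxidation, in which the electron-rich aryl group (ortho and para methoxy donors) migrates in preference to hydride to give the aryl formate, which acid-catalysed methanolysis cleaves to the phenol; no stereocentre is formed.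

**Step 2**
Reactants: 3 2,3,4-trimethoxyphenol
Product: 5 2-hydroxy-3,4,5-trimethoxybenzaldehyde, via benzylic alcohol 4 (not isolated)
Conditions: MgCl2 (1.5 equiv), Et3N (3.75 equiv), (CH2O)n (6.8 equiv), MeCN, reflux; 1 M HCl work-up
Reagents that add atoms: paraformaldehyde (reacts as formaldehyde), C=O
Why: Magnesium-mediated ortho-formylation (Casnati–Skattebøl), in which the magnesium phenoxide delivers formaldehyde to the only free ortho position and a second formaldehyde oxidises the benzylic alkoxide by Oppenauer-type hydride transfer; no stereocentre is formed.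

**Step 3**
Reactants: 6 anisole; 7 methoxyacetyl chloride
Product: 8 2-methoxy-1-(4-methoxyphenyl)ethan-1-one
Conditions: AlCl3 (1.2 equiv), CH2Cl2, 0 °C
Reagents that add atoms: none
Why: Friedel–Crafts acylation, directed para by the methoxy group of anisole, and the deactivated aryl ketone product does not react a second time.

**Step 4**
Reactants: 8 2-methoxy-1-(4-methoxyphenyl)ethan-1-one
Product: 10 1-methoxy-4-(methoxyethynyl)benzene, via (Z)-enol triflate 9 (not isolated)
Conditions: LiN(SiMe3)2 (1.1 equiv), THF, −78 °C; PhNTf2 (1.1 equiv), −78 to 0 °C; then KOtBu (1.5 equiv), −78 °C to rt; filtration through basic Al2O3, store cold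
Reagents that add atoms: none
Why: Enol triflate formation followed by β-elimination: the ketone has a single enolisable position, the lithium-chelated (Z)-enolate is O-triflated by PhNTf2, and KOtBu effects anti E2 loss of triflate (vinylic H trans to OTf) to give the ynol ether, which cannot undergo retro-ene loss because it is a methyl ether.

**Step 5**
Reactants: 5 2-hydroxy-3,4,5-trimethoxybenzaldehyde; 10 1-methoxy-4-(methoxyethynyl)benzene
Product: 11 auranetin (3,6,7,8-tetramethoxy-2-(4-methoxyphenyl)-4H-chromen-4-one)
Conditions: [Cp*RhCl2]2 (2.5 mol %), Cu(OAc)2 (2.1 equiv, anhydrous), K2CO3 (1.1 equiv), 4 Å MS, 1,4-dioxane, 80 °C, N2; 10 (1.5 equiv) added over 4 h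
Reagents that add atoms: none
Why: Proposed new method: a trivalent-rhodium-catalysed oxidative aldehyde C–H/phenol O–H [4+2] annulation with an aryl ynol ether as the two-carbon partner, in which the phenoxide of 5 binds Cp*Rh(OAc)2, acetate-assisted cleavage of the formyl C–H gives a five-membered acyl rhodacycle, the ynol ether inserts into the Rh–acyl bond with the acyl carbon going to the oxygen-bearing (electrophilic, oxocarbenium-like) alkyne carbon and rhodium to the nucleophilic aryl-bearing carbon, C–O reductive elimination from the seven-membered oxarhodacycle closes ring C (new C4–C3 and O1–C2 bonds) and Cu(OAc)2 returns monovalent rhodium to the trivalent state; the closest known reaction type is the rhodium-catalysed oxidative coupling of salicylaldehydes with diaryl or dialkyl alkynes to 2,3-disubstituted chromones, here extended to an ynol ether so that the 3-methoxy group arrives with the alkyne, while the carbonate buffer, molecular sieves, silver-free conditions and slow addition protect the acid-sensitive ynol ether.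

**Compound list**
1 | 2,3,4-trimethoxybenzaldehyde | COc1ccc(C=O)c(OC)c1OC | starting material
2 | aryl formate (2,3,4-trimethoxyphenyl formate), formed in the flask | COc1ccc(OC=O)c(OC)c1OC | intermediate
3 | 2,3,4-trimethoxyphenol | COc1ccc(O)c(OC)c1OC | intermediate
4 | benzylic alcohol (6-(hydroxymethyl)-2,3,4-trimethoxyphenol), formed in the flask | COc1cc(CO)c(O)c(OC)c1OC | intermediate
5 | 2-hydroxy-3,4,5-trimethoxybenzaldehyde | COc1cc(C=O)c(O)c(OC)c1OC | intermediate
6 | anisole | COc1ccccc1 | starting material
7 | methoxyacetyl chloride | COCC(=O)Cl | starting material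
8 | 2-methoxy-1-(4-methoxyphenyl)ethan-1-one | COCC(=O)c1ccc(OC)cc1 | intermediate
9 | (Z)-enol triflate ((Z)-2-methoxy-1-(4-methoxyphenyl)ethenyl trifluoromethanesulfonate), formed in the flask | CO/C=C(\OS(=O)(=O)C(F)(F)F)c1ccc(OC)cc1 | intermediate
10 | 1-methoxy-4-(methoxyethynyl)benzene | COC#Cc1ccc(OC)cc1 | intermediate
11 | auranetin (3,6,7,8-tetramethoxy-2-(4-methoxyphenyl)-4H-chromen-4-one) | COc1ccc(-c2oc3c(OC)c(OC)c(OC)cc3c(=O)c2OC)cc1 | target

**Step count and risks**
Total steps: 5. Longest linear sequence: 3 steps (1 → 3 → 5 → 11, or 6 + 7 → 8 → 10 → 11).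

The three steps most likely to fail:

Step 5 (the proposed new annulation). The risks are insertion with the opposite regiochemistry (giving the 3-aryl-2-methoxy isomer), loss of the ynol ether by acid-promoted hydration or by [2+2] reaction with the aldehyde, and decarbonylation of the acyl rhodacycle. The fallback uses only known chemistry, sets out from 3 and comes back to the route at 11. Ortho-acetylation of 3 (AcOH, BF3·OEt2, 90 °C) gives 1-(2-hydroxy-3,4,5-trimethoxyphenyl)ethan-1-one F1. Claisen–Schmidt condensation of F1 with 4-methoxybenzaldehyde (KOH, EtOH, rt) gives (E)-1-(2-hydroxy-3,4,5-trimethoxyphenyl)-3-(4-methoxyphenyl)prop-2-en-1-one F2. Algar–Flynn–Oyamada oxidative cyclisation of F2 (30% H2O2, NaOH, MeOH, 0 °C to rt) gives 3-hydroxy-6,7,8-trimethoxy-2-(4-methoxyphenyl)-4H-chromen-4-one F3; the free 6'-position favours the flavonol over the aurone. O-Methylation of F3 (MeI, K2CO3, acetone, reflux) gives 11.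

Step 4 (one-pot triflation and elimination). The electron-rich aryl methyl ynol ether is acid-labile and may not survive isolation, and triflation of the chelated enolate may be slow. The fallback builds the C(sp2)–C(sp) bond by cross-coupling instead of elimination, sets out from anisole 6 and comes back at 10. Para-iodination of 6 (NIS, CF3CO2H cat., MeCN, rt) gives 4-iodoanisole F4. In a second flask, chloroacetaldehyde dimethyl acetal and LiNEt2 (3 equiv, THF, 0 °C) give lithium methoxyacetylide F5, and ZnCl2 converts it into (methoxyethynyl)zinc chloride F6. Negishi coupling of F6 with F4 (Pd(PPh3)4, a zerovalent palladium catalyst, 5 mol %, THF, rt) gives 10.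

Step 3 (Friedel–Crafts acylation). AlCl3 can decarbonylate methoxyacetyl chloride to a methoxymethyl cation or cleave a methyl ether, and some ortho isomer may form. The fallback replaces electrophilic acylation by a Weinreb ketone synthesis, sets out from 7 and comes back at 8. Treatment of 7 with MeNHOMe·HCl and Et3N (CH2Cl2, 0 °C) gives N,2-dimethoxy-N-methylacetamide F7. Addition of commercial 4-MeOC6H4MgBr to F7 (THF, 0 °C, then aqueous NH4Cl) gives 8 without over-addition.

**Further compounds**
F1 | step 5 | 1-(2-hydroxy-3,4,5-trimethoxyphenyl)ethan-1-one | CC(=O)c1cc(OC)c(OC)c(OC)c1O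
F2 | step 5 | (E)-1-(2-hydroxy-3,4,5-trimethoxyphenyl)-3-(4-methoxyphenyl)prop-2-en-1-one | COc1ccc(/C=C/C(=O)c2cc(OC)c(OC)c(OC)c2O)cc1
F3 | step 5 | 3-hydroxy-6,7,8-trimethoxy-2-(4-methoxyphenyl)-4H-chromen-4-one | COc1ccc(-c2oc3c(OC)c(OC)c(OC)cc3c(=O)c2O)cc1
F4 | step 4 | 4-iodoanisole | COc1ccc(I)cc1
F5 | step 4 | lithium methoxyacetylide | COC#C[Li]
F6 | step 4 | (methoxyethynyl)zinc chloride | COC#C[Zn]Cl
F7 | step 3 | N,2-dimethoxy-N-methylacetamide | COCC(=O)N(C)OC
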